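**Plan**

- Cuts, in retrosynthetic order: the five O–CH3 bonds and the four aryl–CHO bonds; then O1–C2 and C2–C3 of the pyran ring together; then the C4–isobutyl bond and the side-chain C=C bonds.
- Enabling feature: C2 stands at the acetal oxidation level between O1 and ring B, and the isopropyl group on the neighbouring C3 can be read as a reduced isopropenyl group, the trace a tertiary cation leaves when a C3=CMe2 alkene adds to an O1=C2 carbenium ion.
- Forward: the ring A aldehyde is dibrominated (blocking C6 and C8), protected and homologated to a cinnamyl phosphate; asymmetric SN2′ alkylation, cross-metathesis and deprotection give the chiral alkenyl phenol.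
- The pyran ring then closes between this phenol and 2,4,6-trimethoxybenzaldehyde; hydrogenation with debromination, fourfold formylation and demethylation complete rings A and B.
- Stereochemistry: C4 comes from the chiral copper catalyst; C3 and C2 are relayed from C4 in the ring closure (allylic 1,3-strain for C3, E-carbenium ion in a chair for C2).

Key step: step 9

Assumption: the target is taken as the all-trans (2R,3R,4R) chroman that the given SMILES encodes; the antipode of the diphosphine in step 6 that delivers the R centre is fixed in a first run and then kept.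

**Route**

Step 1
Reactants: 1 2-hydroxy-4,6-dimethoxybenzaldehyde
Product: 2 3,5-dibromo-2-hydroxy-4,6-dimethoxybenzaldehyde
Conditions: NBS (2.1 equiv), MeCN, 0 °C to rt
Reagents that add atoms: N-bromosuccinimide, O=C1CCC(=O)N1Br
Why: Electrophilic aromatic bromination, in which both open ring positions are ortho or para to three oxygen donors and should take bromine cleanly, installing the groups that later shield C6 and C8 of ring A.

Step 2
Reactants: 2 3,5-dibromo-2-hydroxy-4,6-dimethoxybenzaldehyde
Product: 3 3,5-dibromo-4,6-dimethoxy-2-(methoxymethoxy)benzaldehyde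
Conditions: MOMCl (1.5 equiv), i-Pr2NEt (2 equiv), CH2Cl2, 0 °C to rt
Reagents that add atoms: chloromethyl methyl ether, COCCl
Why: O-alkylation of the phenol (MOM protection) masks the acidic OH for the hydride and Grignard steps that follow.

Step 3
Reactants: 3 3,5-dibromo-4,6-dimethoxy-2-(methoxymethoxy)benzaldehyde
Product: 4 ethyl (E)-3-[3,5-dibromo-4,6-dimethoxy-2-(methoxymethoxy)phenyl]prop-2-enoate
Conditions: (EtO)2P(O)CH2CO2Et, NaH, THF, 0 °C to rt
Reagents that add atoms: triethyl phosphonoacetate, CCOC(=O)CP(=O)(OCC)OCC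
Why: Horner–Wadsworth–Emmons olefination of a non-enolisable aryl aldehyde with a stabilised phosphonate should give the E-cinnamate.

Step 4
Reactants: 4 ethyl (E)-3-[3,5-dibromo-4,6-dimethoxy-2-(methoxymethoxy)phenyl]prop-2-enoate
Product: 5 (E)-3-[3,5-dibromo-4,6-dimethoxy-2-(methoxymethoxy)phenyl]prop-2-en-1-ol
Conditions: i-Bu2AlH (2.5 equiv), CH2Cl2, −78 °C; aq potassium sodium tartrate
Reagents that add atoms: none
Why: 1,2-Reduction of the unsaturated ester by the aluminium hydride at low temperature should give the allylic alcohol and leave the aryl bromides and the MOM ether alone.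

Step 5
Reactants: 5 (E)-3-[3,5-dibromo-4,6-dimethoxy-2-(methoxymethoxy)phenyl]prop-2-en-1-ol
Product: 6 (E)-3-[3,5-dibromo-4,6-dimethoxy-2-(methoxymethoxy)phenyl]prop-2-en-1-yl diethyl phosphate
Conditions: (EtO)2P(O)Cl, pyridine, DMAP (cat), CH2Cl2, 0 °C
Reagents that add atoms: diethyl chlorophosphate, CCOP(=O)(Cl)OCC
Why: O-phosphorylation of the primary allylic alcohol gives a leaving group that, unlike a halide on so electron-rich a cinnamyl system, should not ionise on handling.

Step 6
Reactants: 6 (E)-3-[3,5-dibromo-4,6-dimethoxy-2-(methoxymethoxy)phenyl]prop-2-en-1-yl diethyl phosphate; 7 isobutylmagnesium bromide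
Product: 8 (3R)-3-[3,5-dibromo-4,6-dimethoxy-2-(methoxymethoxy)phenyl]-5-methylhex-1-ene
Conditions: 7 (1.5 equiv, slow addition), CuBr·SMe2 (5 mol %), Taniaphos (ferrocenyl diphosphine, 6 mol %), CH2Cl2, −78 °C
Reagents that add atoms: none
Why: Copper-catalysed asymmetric allylic alkylation with a Grignard reagent (SN2′), in which the chiral diphosphine–copper complex displaces phosphate and couples the isobutyl group at the aryl-bearing carbon, so that the future C4 is set as R under catalyst control.

Step 7
Reactants: 8 (3R)-3-[3,5-dibromo-4,6-dimethoxy-2-(methoxymethoxy)phenyl]-5-methylhex-1-ene; 9 2-methylbut-2-ene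
Product: 10 (4R)-4-[3,5-dibromo-4,6-dimethoxy-2-(methoxymethoxy)phenyl]-2,6-dimethylhept-2-ene
Conditions: 9 (as solvent), second-generation Hoveyda–Grubbs catalyst RuCl2(H2IMes)(=CH-C6H4-2-O-i-Pr) (5 mol %), 40 °C, sealed tube
Reagents that add atoms: none
Why: Olefin cross-metathesis, in which the monosubstituted alkene exchanges its methylene for the isopropylidene unit of the partner used in large excess while propene escapes and the allylic stereocentre is not involved.

Step 8
Reactants: 10 (4R)-4-[3,5-dibromo-4,6-dimethoxy-2-(methoxymethoxy)phenyl]-2,6-dimethylhept-2-ene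
Product: 11 2,4-dibromo-6-[(4R)-2,6-dimethylhept-2-en-4-yl]-3,5-dimethoxyphenol
Conditions: conc HCl (cat), MeOH, rt
Reagents that add atoms: none
Why: Acid-catalysed acetal exchange (MOM cleavage) in methanol is mild enough that the freed phenol should not add across the trisubstituted alkene, which needs much stronger acid.

Step 9
Reactants: 11 2,4-dibromo-6-[(4R)-2,6-dimethylhept-2-en-4-yl]-3,5-dimethoxyphenol; 12 2,4,6-trimethoxybenzaldehyde
Product: 14 (2R,3S,4R)-6,8-dibromo-5,7-dimethoxy-4-(2-methylpropyl)-3-(prop-1-en-2-yl)-2-(2,4,6-trimethoxyphenyl)chroman, via aryl trimethylsilyl ether 13 (not isolated)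
Conditions: 12 (1.3 equiv), Me3SiOTf (2.3 equiv), 2,6-di-tert-butyl-4-methylpyridine (2.6 equiv), CH2Cl2 (0.02 M), −78 to −20 °C
Reagents that add atoms: none
Why: Proposed new method: Me3SiOTf silylates the phenol (13) and the carbonyl oxygen of 12, O-attack and loss of hexamethyldisiloxane give the E-aryloxycarbenium ion O1=C2, the trisubstituted alkene adds to it through C3, and the exocyclic tertiary cation gives up a methyl proton to the hindered pyridine to leave the isopropenyl group (should the alkene add to silylated 12 first, SN1 closure of O1–C2 at the trimethoxybenzylic carbon leads to the same chroman). The closest known reaction type is the oxonia-ene (Prins-type) cyclisation of 5-methylhex-4-en-1-ols with aldehydes or acetals to 2,3-trans-3-isopropenyltetrahydropyrans, which has not been shown with a phenol oxygen as O1 or with so hindered a pair of partners. The pyran ring closes in a six-membered mode that is endo to the O1=C2 bond and exo to the alkene, and because C2 and the alkene stand in a 1,6 relation no oxonia-Cope pathway can erode C4. C3 is controlled by allylic 1,3-strain at C4: the C4–H bond lies in the alkene plane beside the cis methyl group, the carbenium carbon is delivered from the side of ring A, and the isobutyl group therefore ends trans to the isopropenyl group. C2 is controlled by the E geometry of the carbenium ion in a chair-like transition state with the trimethoxyphenyl group and the reacting alkene equatorial (2,3-trans), backed by reversible ionisation of C2–O1 that may let a cis share drift to the trans isomer. The step needs O-attack over C-attack of ring A on the aldehyde and ene closure over protic addition of the phenol to the alkene: bromine at both free positions of ring A shuts off Friedel–Crafts attack and makes O1 a poorer donor, the gem-dimethyl terminus makes C3 the nucleophilic carbon, and the pyridine removes the triflic acid that would otherwise close a 2,2-dimethylchroman.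

Step 10
Reactants: 14 (2R,3S,4R)-6,8-dibromo-5,7-dimethoxy-4-(2-methylpropyl)-3-(prop-1-en-2-yl)-2-(2,4,6-trimethoxyphenyl)chroman
Product: 15 (2R,3R,4R)-5,7-dimethoxy-4-(2-methylpropyl)-3-(propan-2-yl)-2-(2,4,6-trimethoxyphenyl)chroman
Conditions: H2 (1 atm), 10% Pd/C, Et3N (3 equiv), EtOAc–MeOH, rt
Reagents that add atoms: none
Why: Heterogeneous catalytic hydrogenation saturates the 1,1-disubstituted alkene and, with amine present, hydrogenolyses both aryl C–Br bonds while keeping the medium basic so that the benzylic C2–O1 bond is spared, and no stereocentre is touched (the C3 descriptor changes from S to R by priority only).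

Step 11
Reactants: 15 (2R,3R,4R)-5,7-dimethoxy-4-(2-methylpropyl)-3-(propan-2-yl)-2-(2,4,6-trimethoxyphenyl)chroman
Product: 17 (2R,3R,4R)-2-(3,5-diformyl-2,4,6-trimethoxyphenyl)-5,7-dimethoxy-4-(2-methylpropyl)-3-(propan-2-yl)chroman-6,8-dicarbaldehyde, via tetrakis(α-chloro ether) 16 (not isolated)
Conditions: Cl2CHOMe (12 equiv), TiCl4 (12 equiv), CH2Cl2, −78 to 0 °C; then H2O
Reagents that add atoms: dichloromethyl methyl ether, COC(Cl)Cl; water, O
Why: Rieche formylation (Friedel–Crafts attack of the chloro(methoxy)methyl cation, then hydrolysis) at the four free ring positions, each flanked by two oxygen donors and therefore still reactive enough for a second formyl group per ring, as in phloroglucinol trimethyl ethers.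

Step 12
Reactants: 17 (2R,3R,4R)-2-(3,5-diformyl-2,4,6-trimethoxyphenyl)-5,7-dimethoxy-4-(2-methylpropyl)-3-(propan-2-yl)chroman-6,8-dicarbaldehyde
Product: 18 sideroxylonal C, (2R,3R,4R)-2-(3,5-diformyl-2,4,6-trihydroxyphenyl)-5,7-dihydroxy-4-(2-methylpropyl)-3-(propan-2-yl)chroman-6,8-dicarbaldehyde
Conditions: BCl3 (15 equiv), CH2Cl2, −78 °C to rt; then H2O
Reagents that add atoms: none
Why: Chelation-assisted Lewis-acid cleavage of aryl methyl ethers, in which every methoxy group lies ortho to a formyl group so that boron bridges the two oxygens and chloride removes the methyl group, whereas O1–C2 is a hindered secondary ether on a ring B made electron-poor by its two formyl groups.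

**Compound list**

1 | 2-hydroxy-4,6-dimethoxybenzaldehyde | COc1cc(O)c(C=O)c(OC)c1 | starting material
2 | 3,5-dibromo-2-hydroxy-4,6-dimethoxybenzaldehyde | COc1c(Br)c(O)c(C=O)c(OC)c1Br | intermediate
3 | 3,5-dibromo-4,6-dimethoxy-2-(methoxymethoxy)benzaldehyde | COCOc1c(Br)c(OC)c(Br)c(OC)c1C=O | intermediate
4 | ethyl (E)-3-[3,5-dibromo-4,6-dimethoxy-2-(methoxymethoxy)phenyl]prop-2-enoate | CCOC(=O)/C=C/c1c(OCOC)c(Br)c(OC)c(Br)c1OC | intermediate
5 | (E)-3-[3,5-dibromo-4,6-dimethoxy-2-(methoxymethoxy)phenyl]prop-2-en-1-ol | OC/C=C/c1c(OCOC)c(Br)c(OC)c(Br)c1OC | intermediate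
6 | (E)-3-[3,5-dibromo-4,6-dimethoxy-2-(methoxymethoxy)phenyl]prop-2-en-1-yl diethyl phosphate | CCOP(=O)(OCC)OC/C=C/c1c(OCOC)c(Br)c(OC)c(Br)c1OC | intermediate
7 | isobutylmagnesium bromide | CC(C)C[Mg]Br | starting material
8 | (3R)-3-[3,5-dibromo-4,6-dimethoxy-2-(methoxymethoxy)phenyl]-5-methylhex-1-ene | CC(C)C[C@H](C=C)c1c(OCOC)c(Br)c(OC)c(Br)c1OC | intermediate
9 | 2-methylbut-2-ene | CC=C(C)C | starting material
10 | (4R)-4-[3,5-dibromo-4,6-dimethoxy-2-(methoxymethoxy)phenyl]-2,6-dimethylhept-2-ene | CC(C)C[C@H](C=C(C)C)c1c(OCOC)c(Br)c(OC)c(Br)c1OC | intermediate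
11 | 2,4-dibromo-6-[(4R)-2,6-dimethylhept-2-en-4-yl]-3,5-dimethoxyphenol | CC(C)C[C@H](C=C(C)C)c1c(O)c(Br)c(OC)c(Br)c1OC | intermediate
12 | 2,4,6-trimethoxybenzaldehyde | COc1cc(OC)c(C=O)c(OC)c1 | starting material
13 | {2,4-dibromo-6-[(4R)-2,6-dimethylhept-2-en-4-yl]-3,5-dimethoxyphenoxy}trimethylsilane (formed in the flask, not isolated) | CC(C)C[C@H](C=C(C)C)c1c(O[Si](C)(C)C)c(Br)c(OC)c(Br)c1OC | intermediate
14 | (2R,3S,4R)-6,8-dibromo-5,7-dimethoxy-4-(2-methylpropyl)-3-(prop-1-en-2-yl)-2-(2,4,6-trimethoxyphenyl)chroman | CC(C)C[C@H]1c2c(OC)c(Br)c(OC)c(Br)c2O[C@@H](c2c(OC)cc(OC)cc2OC)[C@@H]1C(C)=C | intermediate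
15 | (2R,3R,4R)-5,7-dimethoxy-4-(2-methylpropyl)-3-(propan-2-yl)-2-(2,4,6-trimethoxyphenyl)chroman | CC(C)C[C@H]1c2c(OC)cc(OC)cc2O[C@@H](c2c(OC)cc(OC)cc2OC)[C@@H]1C(C)C | intermediate
16 | (2R,3R,4R)-6,8-bis[chloro(methoxy)methyl]-2-{3,5-bis[chloro(methoxy)methyl]-2,4,6-trimethoxyphenyl}-5,7-dimethoxy-4-(2-methylpropyl)-3-(propan-2-yl)chroman (epimers at the four CHCl carbons, formed in the flask, not isolated) | CC(C)C[C@H]1c2c(OC)c(C(Cl)OC)c(OC)c(C(Cl)OC)c2O[C@@H](c2c(OC)c(C(Cl)OC)c(OC)c(C(Cl)OC)c2OC)[C@@H]1C(C)C | intermediate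
17 | (2R,3R,4R)-2-(3,5-diformyl-2,4,6-trimethoxyphenyl)-5,7-dimethoxy-4-(2-methylpropyl)-3-(propan-2-yl)chroman-6,8-dicarbaldehyde | CC(C)C[C@H]1c2c(OC)c(C=O)c(OC)c(C=O)c2O[C@@H](c2c(OC)c(C=O)c(OC)c(C=O)c2OC)[C@@H]1C(C)C | intermediate
18 | sideroxylonal C, (2R,3R,4R)-2-(3,5-diformyl-2,4,6-trihydroxyphenyl)-5,7-dihydroxy-4-(2-methylpropyl)-3-(propan-2-yl)chroman-6,8-dicarbaldehyde | CC(C)C[C@H]1c2c(O)c(C=O)c(O)c(C=O)c2O[C@@H](c2c(O)c(C=O)c(O)c(C=O)c2O)[C@@H]1C(C)C | target

**Step count and risks**

Total step count: 12. Longest linear sequence: 12 steps (1 to 18); 7, 9 and 12 are bought.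

Steps most likely to fail:

1. Step 9 (proposed new method). The hindered silyl ether oxygen may fail to condense with the donor-rich aldehyde, so that stray acid adds the phenol across the alkene instead. Ring closure may also show poor facial selectivity at the carbenium carbon, because a chair with the isobutyl group and the alkene axial relieves peri strain against the C5 methoxy group and leads to the 2,3-cis chroman. The fallback replaces the ene closure by a hetero-Diels–Alder reaction of an ortho-quinone methide, a known way to 2-aryl-3,4-dialkylchromans. It sets out from 1, 7 and 12 and returns at 15. Addition of excess 7 to 1 (THF, 0 °C) should give racemic 2-(1-hydroxy-3-methylbutyl)-3,5-dimethoxyphenol F1. Addition of 7 to 12 should give racemic 3-methyl-1-(2,4,6-trimethoxyphenyl)butan-1-ol F2, which is dehydrated (TsOH cat, toluene, 60 °C) to (E)-1,3,5-trimethoxy-2-(3-methylbut-1-en-1-yl)benzene F3. Heating F1 with excess F3 (toluene, 110 °C) generates the quinone methide, and its inverse-demand [4+2] addition to the E-alkene fixes 2,3-trans through the alkene geometry. The 3,4-trans diastereomer, separated from any 3,4-cis isomer by chromatography, is the racemate of 15 and its (2S,3S,4S)-enantiomer F4. F4 is removed by preparative HPLC on a chiral stationary phase, and 15 continues with step 11.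

2. Step 6. The isobutyl group may couple at the unhindered terminus (linear product) because the aryl-bearing carbon is flanked by two ortho substituents, or the catalyst may distinguish the alkene faces poorly. The fallback replaces catalyst control by 1,3-chirality transfer. It sets out from 3 and returns at 10. Claisen–Schmidt condensation of 3 with acetone (NaOH, aq acetone) should give (E)-4-[3,5-dibromo-4,6-dimethoxy-2-(methoxymethoxy)phenyl]but-3-en-2-one F5. Corey–Bakshi–Shibata reduction ((R)-Me-CBS oxazaborolidine, BH3·SMe2, THF, −20 °C) is expected, by the usual model, to give (2S,3E)-4-[3,5-dibromo-4,6-dimethoxy-2-(methoxymethoxy)phenyl]but-3-en-2-ol F6. Esterification with picolinic acid (DCC, DMAP, CH2Cl2) gives the (2S,3E)-picolinate F7. Its anti-SN2′ substitution with 7 and CuBr·SMe2 (THF, −78 to 0 °C), directed by chelation of the pyridyl ester, should give (2E,4R)-4-[3,5-dibromo-4,6-dimethoxy-2-(methoxymethoxy)phenyl]-6-methylhept-2-ene F8. Cross-metathesis of F8 with 9 under the conditions of step 7 then gives 10.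

3. Step 11. TiCl4 may ionise the benzylic C2–O1 ether before ring B is deactivated (ring opening or epimerisation at C2), and the second formylation on each ring may stall. The fallback brings in the four carbons by cross-coupling under neutral or basic conditions. It sets out from 15 and returns at 17. NBS (4.2 equiv, MeCN, 0 °C) should give (2R,3R,4R)-6,8-dibromo-2-(3,5-dibromo-2,4,6-trimethoxyphenyl)-5,7-dimethoxy-4-(2-methylpropyl)-3-(propan-2-yl)chroman F9. Fourfold Suzuki–Miyaura vinylation (CH2=CHBF3K, Pd(OAc)2, SPhos, K2CO3, toluene–H2O, 90 °C) gives (2R,3R,4R)-6,8-diethenyl-2-(3,5-diethenyl-2,4,6-trimethoxyphenyl)-5,7-dimethoxy-4-(2-methylpropyl)-3-(propan-2-yl)chroman F10. Lemieux–Johnson cleavage (OsO4 cat, NaIO4, 2,6-lutidine, dioxane–H2O) then gives 17.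

Further compounds
F1 | step 9 | racemic 2-(1-hydroxy-3-methylbutyl)-3,5-dimethoxyphenol | CC(C)CC(O)c1c(O)cc(OC)cc1OC
F2 | step 9 | racemic 3-methyl-1-(2,4,6-trimethoxyphenyl)butan-1-ol | CC(C)CC(O)c1c(OC)cc(OC)cc1OC
F3 | step 9 | (E)-1,3,5-trimethoxy-2-(3-methylbut-1-en-1-yl)benzene | CC(C)/C=C/c1c(OC)cc(OC)cc1OC
F4 | step 9 | (2S,3S,4S)-5,7-dimethoxy-4-(2-methylpropyl)-3-(propan-2-yl)-2-(2,4,6-trimethoxyphenyl)chroman (enantiomer of 15) | CC(C)C[C@@H]1c2c(OC)cc(OC)cc2O[C@H](c2c(OC)cc(OC)cc2OC)[C@H]1C(C)C
F5 | step 6 | (E)-4-[3,5-dibromo-4,6-dimethoxy-2-(methoxymethoxy)phenyl]but-3-en-2-one | CC(=O)/C=C/c1c(OCOC)c(Br)c(OC)c(Br)c1OC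
F6 | step 6 | (2S,3E)-4-[3,5-dibromo-4,6-dimethoxy-2-(methoxymethoxy)phenyl]but-3-en-2-ol | C[C@H](O)/C=C/c1c(OCOC)c(Br)c(OC)c(Br)c1OC
F7 | step 6 | (2S,3E)-4-[3,5-dibromo-4,6-dimethoxy-2-(methoxymethoxy)phenyl]but-3-en-2-yl pyridine-2-carboxylate | C[C@H](OC(=O)c1ccccn1)/C=C/c1c(OCOC)c(Br)c(OC)c(Br)c1OC
F8 | step 6 | (2E,4R)-4-[3,5-dibromo-4,6-dimethoxy-2-(methoxymethoxy)phenyl]-6-methylhept-2-ene | CC(C)C[C@H](/C=C/C)c1c(OCOC)c(Br)c(OC)c(Br)c1OC
F9 | step 11 | (2R,3R,4R)-6,8-dibromo-2-(3,5-dibromo-2,4,6-trimethoxyphenyl)-5,7-dimethoxy-4-(2-methylpropyl)-3-(propan-2-yl)chroman | CC(C)C[C@H]1c2c(OC)c(Br)c(OC)c(Br)c2O[C@@H](c2c(OC)c(Br)c(OC)c(Br)c2OC)[C@@H]1C(C)C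
F10 | step 11 | (2R,3R,4R)-6,8-diethenyl-2-(3,5-diethenyl-2,4,6-trimethoxyphenyl)-5,7-dimethoxy-4-(2-methylpropyl)-3-(propan-2-yl)chroman | CC(C)C[C@H]1c2c(OC)c(C=C)c(OC)c(C=C)c2O[C@@H](c2c(OC)c(C=C)c(OC)c(C=C)c2OC)[C@@H]1C(C)C
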